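**Strategy.** Everything rests on disconnecting the C2–C3 bond of dihydrofuran ring B. In a 3,4,5-trimethoxybenzyl aryl ether the OCH2 group offers a C2–H bond activated twice, by the lone pair of O1 and by electron-rich ring C. This bond lies 1,5 to a diazo carbon (future C3) on ring A. A chiral dirhodium carboxylate turns this aryldiazoacetate into a carbene that inserts there: one operation makes C2–C3, closes ring B and sets both stereocentres (2R, cis). Bromine at C5 stands in for the carbene-sensitive propenyl group. Afterwards C3 is epimerised to trans, the ester becomes the methyl group, and propenyl is coupled on last.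

Key step: step 5

Assumption: the S-configured phthaloyl-tert-leucinate catalyst is taken to give the 2R series, as with closely related ortho-benzyloxy aryldiazoacetates; if a pilot run shows the opposite sense, Rh2(R-PTTL)4 is used and nothing else changes.

Step 1
Reactants: 1 4-bromo-2-methoxyphenol
Product: 2 4-bromo-2-iodo-6-methoxyphenol
Conditions: NaI, aq. NaOCl (slow addition), NaOH, MeOH, 0 °C; then Na2S2O3, dilute HCl
Reagents that add atoms: sodium iodide, [Na+].[I-]
Why: Electrophilic aromatic iodination of the phenoxide by hypoiodite made in situ: the O− group outweighs the methoxy group as director, its para position carries bromine and one ortho position carries OMe, so only the remaining ortho carbon can react and a second iodination is excluded.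

Step 2
Reactants: 2 4-bromo-2-iodo-6-methoxyphenol, 3 3,4,5-trimethoxybenzyl chloride
Product: 4 5-bromo-1-iodo-3-methoxy-2-[(3,4,5-trimethoxyphenyl)methoxy]benzene
Conditions: K2CO3, DMF, 60 °C
Reagents that add atoms: none
Why: Williamson ether synthesis: the phenoxide displaces chloride from a primary benzylic carbon by SN2, the mild carbonate base leaves both aryl halides alone, and moderate heating overcomes the crowding by the two ortho substituents.

Step 3
Reactants: 4 5-bromo-1-iodo-3-methoxy-2-[(3,4,5-trimethoxyphenyl)methoxy]benzene, 5 dimethyl oxalate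
Product: 7 methyl 2-[5-bromo-3-methoxy-2-(3,4,5-trimethoxybenzyloxy)phenyl]-2-oxoacetate, via arylmagnesium chloride 6 (not isolated)
Conditions: iPrMgCl·LiCl, THF, −20 °C; transfer into dimethyl oxalate (3 equiv), THF, −50 °C; aq. NH4Cl
Reagents that add atoms: none
Why: Iodine–magnesium exchange with the turbo-Grignard reagent is much faster than bromine–magnesium exchange and is helped by the neighbouring ether oxygen, and acylation of the aryl Grignard by inverse addition to excess dimethyl oxalate stops at the keto ester because the chelated magnesium hemiketal persists until the quench.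

Step 4
Reactants: 7 methyl 2-[5-bromo-3-methoxy-2-(3,4,5-trimethoxybenzyloxy)phenyl]-2-oxoacetate
Product: 9 methyl 2-[5-bromo-3-methoxy-2-(3,4,5-trimethoxybenzyloxy)phenyl]-2-diazoacetate, via tosylhydrazone 8 (not isolated)
Conditions: TsNHNH2, toluene, 90 °C; cool to rt, then DBU, CH2Cl2, rt, dark
Reagents that add atoms: p-toluenesulfonyl hydrazide, Cc1ccc(cc1)S(=O)(=O)NN
Why: Hydrazone condensation at the activated ketone followed by base-induced loss of p-toluenesulfinate (Bamford–Stevens type diazo synthesis) is a standard entry to aryldiazoacetates, spares the benzylic ether and the aryl bromide, and saves a separate arylacetate homologation and a sulfonyl azide.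

Step 5
Reactants: 9 methyl 2-[5-bromo-3-methoxy-2-(3,4,5-trimethoxybenzyloxy)phenyl]-2-diazoacetate
Product: 10 methyl (2R,3S)-5-bromo-7-methoxy-2-(3,4,5-trimethoxyphenyl)-2,3-dihydrobenzofuran-3-carboxylate (cis: ring C and the ester on the same face of ring B)
Conditions: Rh2(S-PTTL)4 (dirhodium tetrakis[N-phthaloyl-(S)-tert-leucinate], 2 mol %), toluene, 4 Å molecular sieves, −60 °C
Reagents that add atoms: none
Why: The diazo carbon binds at an axial site of Rh2(S-PTTL)4 and N2 leaves, giving an electrophilic rhodium carbene at C3 tempered by donor ring A and the acceptor ester; it then takes up one OCH2 hydrogen and bonds to C2 in a single asynchronous event, with the partial positive charge at C2 carried by O1 and ring C. The closest known reaction type is the enantioselective intramolecular C–H insertion of ortho-(benzyloxy)aryldiazoacetates under chiral dirhodium tetracarboxylate catalysis, which gives cis-2-aryl-2,3-dihydrobenzofuran-3-carboxylates. Ring B closes by 1,5-insertion as a five-membered ring made of C3, C3a, C7a, O1 and C2, whereas attack on O1 would need a four-membered ylide and attack on ring C a larger ring, so both are disfavoured. C2 is controlled by the catalyst: the wall of four phthaloyl-tert-leucinate ligands leaves one carbene face open and lets only one of the two enantiotopic hydrogens reach it, which fixes 2R. C3 is fixed in the same event by the transition-state geometry, in which ring C turns away from the ligand wall and ends on the same side as the ester, so the kinetic product is the cis (3S) isomer. The step needs chemoselectivity for this C–H bond over carbene dimerisation, arene attack and alkene cyclopropanation, and needs the hydrogen shift to stay concerted; the short rigid ortho tether, the doubly activated C2–H bond, bromine in place of propenyl, and low temperature in non-polar toluene secure this.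

Step 6
Reactants: 10 methyl (2R,3S)-5-bromo-7-methoxy-2-(3,4,5-trimethoxyphenyl)-2,3-dihydrobenzofuran-3-carboxylate
Product: 11 methyl (2R,3R)-5-bromo-7-methoxy-2-(3,4,5-trimethoxyphenyl)-2,3-dihydrobenzofuran-3-carboxylate (trans)
Conditions: NaOMe (0.3 equiv), MeOH/THF, 0 °C to rt; AcOH quench; recrystallise
Reagents that add atoms: none
Why: Base-catalysed epimerisation through the ester enolate: C3–H is benzylic and alpha to the ester, equilibrium reprotonation places the ester anti to ring C (3R), C2 has no acidic hydrogen and stays R, and substoichiometric methoxide in the matching alcohol avoids ester exchange and keeps E1cB opening of ring B slow.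

Step 7
Reactants: 11 methyl (2R,3R)-5-bromo-7-methoxy-2-(3,4,5-trimethoxyphenyl)-2,3-dihydrobenzofuran-3-carboxylate
Product: 12 [(2R,3S)-5-bromo-7-methoxy-2-(3,4,5-trimethoxyphenyl)-2,3-dihydrobenzofuran-3-yl]methanol (trans)
Conditions: LiAlH4, THF, 0 °C; aqueous NaOH work-up
Reagents that add atoms: none
Why: Hydride reduction of the ester to the primary alcohol is faster at 0 °C than deprotonation at C3 and leaves the aryl bromide, the aryl ethers and the C2–O1 bond untouched, so both centres are kept (the C3 descriptor becomes S only through a change of priorities).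

Step 8
Reactants: 12 [(2R,3S)-5-bromo-7-methoxy-2-(3,4,5-trimethoxyphenyl)-2,3-dihydrobenzofuran-3-yl]methanol
Product: 13 [(2R,3S)-5-bromo-7-methoxy-2-(3,4,5-trimethoxyphenyl)-2,3-dihydrobenzofuran-3-yl]methyl 4-methylbenzenesulfonate
Conditions: TsCl, Et3N, DMAP (10 mol %), CH2Cl2, 0 °C to rt
Reagents that add atoms: p-toluenesulfonyl chloride, Cc1ccc(cc1)S(=O)(=O)Cl
Why: Sulfonylation of an unhindered primary alcohol under nucleophilic catalysis by DMAP touches no stereocentre and turns the hydroxyl group into a leaving group for hydride.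

Step 9
Reactants: 13 [(2R,3S)-5-bromo-7-methoxy-2-(3,4,5-trimethoxyphenyl)-2,3-dihydrobenzofuran-3-yl]methyl 4-methylbenzenesulfonate
Product: 14 (2R,3R)-5-bromo-7-methoxy-3-methyl-2-(3,4,5-trimethoxyphenyl)-2,3-dihydrobenzofuran (trans)
Conditions: LiEt3BH, THF, 0 °C to rt
Reagents that add atoms: none
Why: SN2 hydride displacement: triethylborohydride is a very strong nucleophile and a weak base, so substitution at the primary carbon should outrun E2 loss of the benzylic C3–H, while the aryl bromide and aryl methyl ethers are inert at or below room temperature and C3 (R again by priorities only) is not involved.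

Step 10
Reactants: 14 (2R,3R)-5-bromo-7-methoxy-3-methyl-2-(3,4,5-trimethoxyphenyl)-2,3-dihydrobenzofuran, 15 (E)-1-propenylboronic acid pinacol ester
Product: 16 (2R,3R)-7-methoxy-3-methyl-5-[(E)-prop-1-enyl]-2-(3,4,5-trimethoxyphenyl)-2,3-dihydrobenzofuran
Conditions: Pd(dppf)Cl2·CH2Cl2 (5 mol %), K2CO3, 1,4-dioxane/H2O, 85 °C
Reagents that add atoms: none
Why: Suzuki–Miyaura coupling: zerovalent palladium inserts into the C5–Br bond, the alkenyl group passes from boron to palladium and reductive elimination retains the E geometry, and with the ester gone neither C2 nor C3 is base-labile.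

**Compound list**

1 | 4-bromo-2-methoxyphenol | COc1cc(Br)ccc1O | starting material
2 | 4-bromo-2-iodo-6-methoxyphenol | Ic1cc(Br)cc(OC)c1O | intermediate
3 | 3,4,5-trimethoxybenzyl chloride | COc1cc(CCl)cc(OC)c1OC | starting material
4 | 5-bromo-1-iodo-3-methoxy-2-[(3,4,5-trimethoxyphenyl)methoxy]benzene | Ic1cc(Br)cc(OC)c1OCc1cc(OC)c(OC)c(OC)c1 | intermediate
5 | dimethyl oxalate | COC(=O)C(=O)OC | starting material
6 | [5-bromo-3-methoxy-2-(3,4,5-trimethoxybenzyloxy)phenyl]magnesium chloride | COc1cc(Br)cc([Mg]Cl)c1OCc1cc(OC)c(OC)c(OC)c1 | intermediate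
7 | methyl 2-[5-bromo-3-methoxy-2-(3,4,5-trimethoxybenzyloxy)phenyl]-2-oxoacetate | COC(=O)C(=O)c1cc(Br)cc(OC)c1OCc1cc(OC)c(OC)c(OC)c1 | intermediate
8 | methyl 2-[5-bromo-3-methoxy-2-(3,4,5-trimethoxybenzyloxy)phenyl]-2-(2-tosylhydrazinylidene)acetate (C=N geometry not defined) | COC(=O)C(=NNS(=O)(=O)c1ccc(C)cc1)c1cc(Br)cc(OC)c1OCc1cc(OC)c(OC)c(OC)c1 | intermediate
9 | methyl 2-[5-bromo-3-methoxy-2-(3,4,5-trimethoxybenzyloxy)phenyl]-2-diazoacetate | COC(=O)C(=[N+]=[N-])c1cc(Br)cc(OC)c1OCc1cc(OC)c(OC)c(OC)c1 | intermediate
10 | methyl (2R,3S)-5-bromo-7-methoxy-2-(3,4,5-trimethoxyphenyl)-2,3-dihydrobenzofuran-3-carboxylate (cis) | Brc1cc(OC)c2c(c1)[C@H](C(=O)OC)[C@H](c1cc(OC)c(OC)c(OC)c1)O2 | intermediate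
11 | methyl (2R,3R)-5-bromo-7-methoxy-2-(3,4,5-trimethoxyphenyl)-2,3-dihydrobenzofuran-3-carboxylate (trans) | Brc1cc(OC)c2c(c1)[C@@H](C(=O)OC)[C@H](c1cc(OC)c(OC)c(OC)c1)O2 | intermediate
12 | [(2R,3S)-5-bromo-7-methoxy-2-(3,4,5-trimethoxyphenyl)-2,3-dihydrobenzofuran-3-yl]methanol (trans) | Brc1cc(OC)c2c(c1)[C@@H](CO)[C@H](c1cc(OC)c(OC)c(OC)c1)O2 | intermediate
13 | [(2R,3S)-5-bromo-7-methoxy-2-(3,4,5-trimethoxyphenyl)-2,3-dihydrobenzofuran-3-yl]methyl 4-methylbenzenesulfonate (trans) | Brc1cc(OC)c2c(c1)[C@@H](COS(=O)(=O)c1ccc(C)cc1)[C@H](c1cc(OC)c(OC)c(OC)c1)O2 | intermediate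
14 | (2R,3R)-5-bromo-7-methoxy-3-methyl-2-(3,4,5-trimethoxyphenyl)-2,3-dihydrobenzofuran (trans) | Brc1cc(OC)c2c(c1)[C@@H](C)[C@H](c1cc(OC)c(OC)c(OC)c1)O2 | intermediate
15 | (E)-1-propenylboronic acid pinacol ester | C/C=C/B1OC(C)(C)C(C)(C)O1 | starting material
16 | (2R,3R)-7-methoxy-3-methyl-5-[(E)-prop-1-enyl]-2-(3,4,5-trimethoxyphenyl)-2,3-dihydrobenzofuran | C/C=C/c1cc(OC)c2c(c1)[C@@H](C)[C@H](c1cc(OC)c(OC)c(OC)c1)O2 | target

Total step count: 10. Longest linear sequence: 10 steps (1 to 16).

**Steps most likely to fail**

**Step 5.**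
- What may go wrong: the two enantiotopic OCH2 hydrogens may be told apart incompletely, because the C7 methoxy group twists the ether out of the plane of ring A. The reaction may also drift towards a stepwise hydride shift, which would erode cis selectivity and enantiomeric purity.
- A small shortfall should be made up by recrystallising 11 or 12.
- For a serious shortfall, the source of enantiopurity is moved from the catalyst to a covalent resolution. The fallback sets out from 9 and comes back at 12.
- Achiral Rh2(OAc)4 in CH2Cl2 should convert 9 into the racemic cis ester F1. NaOMe in MeOH should then give the racemic trans ester F2, and LiAlH4 the racemic trans alcohol F3.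
- Acylation with (1S)-camphanic chloride (Et3N, DMAP, CH2Cl2) gives two diastereomers, the camphanate of the (2R,3S)-alcohol F4 and the camphanate of the (2S,3R)-alcohol F5. These are separated by crystallisation or chromatography. With bromine as heavy atom, a crystal structure can also assign the configuration.
- K2CO3 in MeOH then releases 12 from F4.

**Step 6.**
- What may go wrong: the enolate may expel the phenoxide of O1 (E1cB opening of ring B). Loss of the C2 configuration on reclosure, or decomposition, would follow.
- The epimerisation is moved to the aldehyde oxidation level, where a weak amine base is enough. The fallback sets out from 10 and comes back at 12.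
- LiAlH4 (THF, 0 °C) reduces 10 to the (2R,3R)-cis alcohol F6, and a buffered Dess–Martin oxidation gives the (2R,3S)-cis aldehyde F7.
- Catalytic DBU in CH2Cl2 equilibrates F7 to the (2R,3R)-trans aldehyde F8, and NaBH4 in MeOH gives 12.

**Step 9.**
- What may go wrong: the hydride may act as a base at the benzylic C3–H, with E2 loss of sulfonate followed by aromatisation of ring B. Slow hydrodebromination at C5 is also possible.
- The polar displacement is replaced by a base-free radical chain. The fallback sets out from 12, bypasses 13 and comes back at 14.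
- An Appel-type iodination (I2, PPh3, imidazole, toluene) gives the (2R,3R)-primary iodide F9.
- (Me3Si)3SiH with Et3B/air in toluene at rt, run concentrated in silane, then removes iodine. The silyl radical abstracts iodine from the sp3 carbon far faster than bromine from the arene.

**Further compounds**

F1 | step 5 | racemic methyl cis-5-bromo-7-methoxy-2-(3,4,5-trimethoxyphenyl)-2,3-dihydrobenzofuran-3-carboxylate | Brc1cc(OC)c2c(c1)[C@H](C(=O)OC)[C@H](c1cc(OC)c(OC)c(OC)c1)O2.Brc1cc(OC)c2c(c1)[C@@H](C(=O)OC)[C@@H](c1cc(OC)c(OC)c(OC)c1)O2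
F2 | step 5 | racemic methyl trans-5-bromo-7-methoxy-2-(3,4,5-trimethoxyphenyl)-2,3-dihydrobenzofuran-3-carboxylate | Brc1cc(OC)c2c(c1)[C@@H](C(=O)OC)[C@H](c1cc(OC)c(OC)c(OC)c1)O2.Brc1cc(OC)c2c(c1)[C@H](C(=O)OC)[C@@H](c1cc(OC)c(OC)c(OC)c1)O2
F3 | step 5 | racemic trans-[5-bromo-7-methoxy-2-(3,4,5-trimethoxyphenyl)-2,3-dihydrobenzofuran-3-yl]methanol | Brc1cc(OC)c2c(c1)[C@@H](CO)[C@H](c1cc(OC)c(OC)c(OC)c1)O2.Brc1cc(OC)c2c(c1)[C@H](CO)[C@@H](c1cc(OC)c(OC)c(OC)c1)O2
F4 | step 5 | (1S,4R)-camphanate of the (2R,3S)-alcohol | Brc1cc(OC)c2c(c1)[C@@H](COC(=O)[C@@]13CC[C@@](C)(C(=O)O1)C3(C)C)[C@H](c1cc(OC)c(OC)c(OC)c1)O2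
F5 | step 5 | (1S,4R)-camphanate of the (2S,3R)-alcohol | Brc1cc(OC)c2c(c1)[C@H](COC(=O)[C@@]13CC[C@@](C)(C(=O)O1)C3(C)C)[C@@H](c1cc(OC)c(OC)c(OC)c1)O2
F6 | step 6 | [(2R,3R)-5-bromo-7-methoxy-2-(3,4,5-trimethoxyphenyl)-2,3-dihydrobenzofuran-3-yl]methanol (cis) | Brc1cc(OC)c2c(c1)[C@H](CO)[C@H](c1cc(OC)c(OC)c(OC)c1)O2
F7 | step 6 | (2R,3S)-5-bromo-7-methoxy-2-(3,4,5-trimethoxyphenyl)-2,3-dihydrobenzofuran-3-carbaldehyde (cis) | Brc1cc(OC)c2c(c1)[C@H](C=O)[C@H](c1cc(OC)c(OC)c(OC)c1)O2
F8 | step 6 | (2R,3R)-5-bromo-7-methoxy-2-(3,4,5-trimethoxyphenyl)-2,3-dihydrobenzofuran-3-carbaldehyde (trans) | Brc1cc(OC)c2c(c1)[C@@H](C=O)[C@H](c1cc(OC)c(OC)c(OC)c1)O2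
F9 | step 9 | (2R,3R)-5-bromo-3-(iodomethyl)-7-methoxy-2-(3,4,5-trimethoxyphenyl)-2,3-dihydrobenzofuran (trans) | Brc1cc(OC)c2c(c1)[C@@H](CI)[C@H](c1cc(OC)c(OC)c(OC)c1)O2
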